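## Structural features

The target is a flavonol: ring A (benzo) is fused through C4a–C8a to the 4-pyranone ring C, which carries the catechol ring B at C2 and an enolic hydroxyl at C3. There is no stereocentre, so the problem is purely one of regiochemistry and oxidation pattern. Ring A is hexasubstituted, with C5–OH, C6–OMe, C7–OH and C8–OMe between the fusion atoms C4a and C8a. The five free hydroxyls, among them an air-sensitive catechol and a 3-hydroxy-4-pyranone, tolerate acid but not base in the presence of oxygen, so they are best uncovered in the last operation. The real difficulty is to place two methyl ethers and two hydroxyls in alternation on a ring without a free position, and to tell the C5 oxygen from the methoxyls at C6 and C8. Ring A has a local mirror plane through C4a and C7: C6 and C8 bear the same methoxyl, and C5 and C8a both bear oxygen. The key step uses exactly this: an arene that already holds the C4 carbon on C4a, C6–OMe, C7–O and C8–OMe, and has two equivalent bromides at C5 and C8a, takes up O1 on one side (closing ring C) and a methoxyl on the other, and it does not matter which side does which. The oxygen placed at C5 is then the only ether oxygen peri to C4=O, which later allows its methyl group to be removed by chelation while C6–OMe and C8–OMe stay.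

## Logic of the disconnections

16 ⇒ 15. The four O–CH2Ph bonds and the O–CH3 bond at C5 are cut. All five free hydroxyls are thereby masked in a compound that is stable to base and air. A Lewis acid strong enough for the chelated C5 methyl ether would not reliably spare the C3 benzyl ether, which chelates the same carbonyl, so no attempt is made to keep the benzyl groups and one reagent removes all five. The demand on the forward step is that C6–OMe and C8–OMe, which have no chelating neighbour, survive.

15 ⇒ 13 (through 14). The bonds C8a–O1 and C5–OMe are cut, which opens ring C and turns ring A into a symmetric dibromide with the diketone chain on C4a. Both oxygens missing from the ring A precursor arrive in one operation. The forward step requires that the enolate oxygen of 13 arylates before methoxide meets the diketone, and that the bromide left in 14 is substituted, not reduced.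

13 ⇒ 12. The C4 carbonyl is taken back to the carbinol. An acyl carbon flanked by two bromines is a poor acylating agent, but the corresponding aldehyde is a good aldol acceptor, so the C3–C4 bond is better made at the lower oxidation level. The forward oxidation has to be neutral so that the β-hydroxy ketone does not revert to its components.

12 ⇒ 3 + 10 (through 11). The C3–C4 bond is cut. This divides the molecule into a ring A aldehyde and a ring B ketone of similar size, so the route is convergent. 3 cannot enolise, which leaves 11 as the only nucleophile, but 3 is hindered, so the adduct must be quenched cold.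

3 ⇒ 2 ⇒ 1. The two C–Br bonds and then the O–benzyl bond are cut. The bromines go to the only two free positions of ring A, each ortho to one methoxyl and para to the other, so no regiochemical question arises. The gain is a cheap starting material that already holds three of the five oxygens attached to ring A (those at C6, C7 and C8) and the C4 carbon. The forward bromination must leave the benzyl ether intact.

10 ⇒ 5 + 8 (through 9). The bond between C2 and ring B is cut. An aryl nucleophile and an acyl donor that stops at the ketone stage are required, and 8 provides the latter and already carries the C3 oxygen as its benzyl ether.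

5 ⇒ 4 and 8 ⇒ 6 (through 7). Only O–benzyl bonds and an amide C–N bond are cut, which leads back to purchasable compounds.

## Other disconnections considered

Alternative 1: The cut is C4a–C8a, with ring A traced back to an open chain, methyl 8-(benzyloxy)-2,4-dimethoxy-3,5,7-trioxooctanoate (A1). In the forward step, base would form the enolate at the methylene between two carbonyls of A1, and this would attack the ester carbon in an intramolecular Claisen condensation, aromatising to 2-(benzyloxy)-1-(2,4,6-trihydroxy-3,5-dimethoxyphenyl)ethan-1-one (A2). A2 would then be annulated with a protected 3,4-dihydroxybenzoyl donor (Allan–Robinson or Baker–Venkataraman) to the flavonol.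
- In its favour: ring A appears with methoxyls and hydroxyls already differentiated. No halogen, no copper and no demethylation are needed, and on this point it is better than the chosen plan. A2 is symmetric, so either ortho hydroxyl can become O1, which equals the symmetry argument of the chosen plan.
- Against it: A1 has two methoxy-bearing methines between carbonyls and is hard to assemble and to handle. Such chains can lactonise to pyranones or close in the aldol sense, and the ester carbon to be attacked sits next to a second enolisable centre. A2 carries three free phenols, so the annulation needs acylation and rearrangement steps and a final deprotection.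
- Comparison: the structure is solved more directly, but the mechanism rests on less secure ground than two copper substitutions of known type. The step count (chain assembly, cyclisation, two or three annulation steps, deprotection) is not expected to fall below nine.

Alternative 2: The cuts are C6–OMe and C8–OMe. The sequence would begin with commercial quercetin (A3). A3 would be benzylated at all hydroxyls except the chelated one to 3,7-bis(benzyloxy)-2-[3,4-bis(benzyloxy)phenyl]-5-hydroxy-4H-chromen-4-one (A4). A4 would be brominated at C6 and C8 to 3,7-bis(benzyloxy)-2-[3,4-bis(benzyloxy)phenyl]-6,8-dibromo-5-hydroxy-4H-chromen-4-one (A5). In the key step CuBr (monovalent copper) and NaOMe would replace both bromides of A5 to give 3,7-bis(benzyloxy)-2-[3,4-bis(benzyloxy)phenyl]-5-hydroxy-6,8-dimethoxy-4H-chromen-4-one (A6), and hydrogenolysis of A6 would finish.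
- In its favour: A3 supplies the whole carbon skeleton and five of the seven oxygen substituents. Four steps from A3 would suffice, which is clearly better step economy than the chosen plan. The C5 hydroxyl never has to be unmasked. A ring opening and reclosure of the Wessely–Moser type would change nothing because C6 and C8 end up identical. The copper chemistry is of the same type as in the chosen plan.
- Against it: two intermolecular methoxylations are needed, each at a bromide flanked by two oxygen substituents. The C5 phenoxide of A5 makes ring A electron-rich, which should slow substitution and favour hydrodebromination, and partly substituted or reduced products would be hard to separate. Bromination of A4 must also distinguish ring A from the electron-rich ring B.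
- Comparison: the chosen plan needs only one intermolecular methoxylation, at a bromide activated by the peri carbonyl and with no free phenol present, and its halogens are placed before ring B exists. If the double methoxylation of A5 proceeds cleanly, the route from A3 is the shorter and cheaper one. A6 is the same compound as F2 and F3 of the fallbacks below.

Alternative 3: The cuts are C8a–O1, C4a–C4 and O1–C2, all made in one operation. Fluoride would release an aryne from 5-(benzyloxy)-4,6-dimethoxy-2-(trimethylsilyl)-1,3-phenylene bis(trifluoromethanesulfonate) (A7). The carboxylate of 3-[3,4-bis(benzyloxy)phenyl]prop-2-ynoic acid (A8) would bond through oxygen to the aryne carbon that becomes C8a. The aryl anion left at C4a would then pick up the acyl carbon, and the phenoxide set free in that transfer would add to the resulting ynone in a 6-endo closure of ring C. The product would be 7-(benzyloxy)-2-[3,4-bis(benzyloxy)phenyl]-6,8-dimethoxy-4-oxo-4H-chromen-5-yl trifluoromethanesulfonate (A9).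
- In its favour: it is the most convergent of the plans and forms three bonds in one step, which is better than the two of the chosen key step. The C5 oxygen is released from a triflate under mild base, which is gentler than a demethylation.
- Against it: A9 has no oxygen at C3, so a later C3 hydroxylation of an electron-rich flavone is needed. The aryne is flanked by a triflyloxy group on one side and a methoxyl on the other, and these direct the carboxylate to opposite carbons. The aryl anion next to the triflate may expel it (a second aryne) or undergo a thia-Fries shift before it finds the acyl carbon. A 5-exo closure to an aurone-type ring competes with the 6-endo one. A7 is a hexasubstituted arene that itself needs several steps.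
- Comparison: it is bolder in mechanism, but several selectivities are unsecured where the chosen plan has none to secure. With the synthesis of A7 and A8, detriflation, C3 hydroxylation and debenzylation it is expected to be longer than nine steps.

Key step: step 8

Remark on structures: in 13 the acyl-bearing ring carbon is flanked by the two bromines, each bromine by a methoxyl, and the benzyloxy group stands para to the acyl group. Mapped onto the flavone numbering this gives C4a, C5/C8a, C6/C8 and C7, and 15 follows with O1 on C8a and the new methoxyl on C5, so neither structure needs correction. The benzyl ethers of 13 are kept because they tolerate every step up to the last.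

Assumption: 12 forms as a mixture of diastereomers, each racemic, and is used as such, because both stereocentres disappear in steps 7 and 8.

## Route

Step 1
Reactants: 1 syringaldehyde (4-hydroxy-3,5-dimethoxybenzaldehyde)
Product: 2 4-(benzyloxy)-3,5-dimethoxybenzaldehyde
Conditions: BnBr, K2CO3, DMF, 60 °C
Reagents that add atoms: benzyl bromide, BrCc1ccccc1
Why: Williamson ether synthesis; the phenol, acidified by the para formyl group, is fully ionised by carbonate, and the reactive benzylic bromide overcomes the two flanking methoxyls. The benzyl ether survives bromine, lithium bases, the oxidant and methoxide and falls in the final Lewis-acid step.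

Step 2
Reactants: 2 4-(benzyloxy)-3,5-dimethoxybenzaldehyde
Product: 3 4-(benzyloxy)-2,6-dibromo-3,5-dimethoxybenzaldehyde
Conditions: Br2 (2.5 equiv), NaOAc, AcOH, rt → 50 °C, dark
Reagents that add atoms: bromine, BrBr
Why: Electrophilic aromatic bromination; each of the two free ring positions is ortho to one methoxyl and para to the other, which should outweigh the deactivation by the formyl group and the first bromine. NaOAc takes up HBr so that the benzyl ether is not cleaved, and the unactivated benzyl ring is not attacked.

Step 3
Reactants: 4 4-bromocatechol (4-bromobenzene-1,2-diol)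
Product: 5 1,2-bis(benzyloxy)-4-bromobenzene
Conditions: BnBr (2.3 equiv), K2CO3, DMF, 60 °C, argon
Reagents that add atoms: benzyl bromide, BrCc1ccccc1
Why: Double Williamson ether synthesis; exclusion of air keeps the catecholate from oxidising before it is alkylated.

Step 4
Reactants: 6 benzyloxyacetic acid
Product: 8 2-(benzyloxy)-N-methoxy-N-methylacetamide, via acyl imidazole 7 (not isolated)
Conditions: CDI, CH2Cl2, rt; then MeNHOMe·HCl, rt
Reagents that add atoms: N,O-dimethylhydroxylamine hydrochloride, Cl.CNOC
Why: Amide formation through the acyl imidazole; the imidazole released in the activation frees the amine from its hydrochloride, and the ether oxygen is inert.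

Step 5
Reactants: 5 1,2-bis(benzyloxy)-4-bromobenzene; 8 2-(benzyloxy)-N-methoxy-N-methylacetamide
Product: 10 2-(benzyloxy)-1-[3,4-bis(benzyloxy)phenyl]ethan-1-one, via aryllithium 9 (not isolated)
Conditions: n-BuLi, THF, −78 °C; then 8, −78 → 0 °C; aq. NH4Cl
Reagents that add atoms: none
Why: Bromine–lithium exchange followed by Weinreb ketone synthesis; the N-methoxy-N-methyl amide holds the tetrahedral adduct as a lithium chelate until the quench, so the ketone never meets a second equivalent of 9. At −78 °C exchange and addition should outrun deprotonation next to the amide carbonyl.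

Step 6
Reactants: 10 2-(benzyloxy)-1-[3,4-bis(benzyloxy)phenyl]ethan-1-one; 3 4-(benzyloxy)-2,6-dibromo-3,5-dimethoxybenzaldehyde
Product: 12 2-(benzyloxy)-3-[4-(benzyloxy)-2,6-dibromo-3,5-dimethoxyphenyl]-1-[3,4-bis(benzyloxy)phenyl]-3-hydroxypropan-1-one (mixture of diastereomers), via lithium enolate 11 (not isolated)
Conditions: LiHMDS, THF, −78 °C; then 3, −78 °C; AcOH, −78 °C
Reagents that add atoms: none
Why: Lithium aldol addition of the chelated α-alkoxy enolate to a non-enolisable aldehyde made more electrophilic by its two ortho bromines; the acidic quench at −78 °C protonates the hindered aldolate before it can revert. The two new stereocentres (carbinol and benzyloxy carbon) are not controlled and need not be, since step 7 removes the first and step 8 turns the second into the sp2 carbon C3.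

Step 7
Reactants: 12 2-(benzyloxy)-3-[4-(benzyloxy)-2,6-dibromo-3,5-dimethoxyphenyl]-1-[3,4-bis(benzyloxy)phenyl]-3-hydroxypropan-1-one
Product: 13 2-(benzyloxy)-1-[4-(benzyloxy)-2,6-dibromo-3,5-dimethoxyphenyl]-3-[3,4-bis(benzyloxy)phenyl]propane-1,3-dione
Conditions: Dess–Martin periodinane, CH2Cl2, 0 °C → rt
Reagents that add atoms: none
Why: Dess–Martin oxidation of a β-hydroxy ketone to the 1,3-diketone under neutral conditions, which gives the aldol no base-mediated path back to its components. Aryl bromides and benzyl ethers are inert, and the central carbon already carries an oxygen, so it cannot be oxidised further to a tricarbonyl.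

Step 8
Reactants: 13 2-(benzyloxy)-1-[4-(benzyloxy)-2,6-dibromo-3,5-dimethoxyphenyl]-3-[3,4-bis(benzyloxy)phenyl]propane-1,3-dione
Product: 15 3,7-bis(benzyloxy)-2-[3,4-bis(benzyloxy)phenyl]-5,6,8-trimethoxy-4H-chromen-4-one, via 5-bromoflavone 14 (not isolated)
Conditions: CuBr (0.2 equiv), K2CO3, DMF, 90 °C, argon; then NaOMe/MeOH (excess), CuBr (to 1 equiv), EtOAc (cat.), 110 °C
Reagents that add atoms: sodium methoxide, [Na+].[O-]C
Why: Under carbonate 13 exists as its chelating enolate, which binds CuBr (monovalent copper); oxidative addition into one of the two ortho C–Br bonds gives an aryl copper enolate (formally trivalent copper), and C–O reductive elimination forms C8a–O1, an Ullmann-type intramolecular O-arylation of a 1-(2-bromoaryl)-1,3-diketone, which is the established copper route to flavones. Ring C closes in a 6-exo sense with respect to the departing bromide through the enol oxygen of the ring B carbonyl; C-arylation would require a four-membered ring and is excluded. No stereocentre is formed, and the benzyloxy-bearing carbon of 13 becomes the sp2 carbon C3. The two bromides are interchanged by rotation about the aryl–carbonyl bond, so either closure gives the same 14. Methoxide is held back until 13 is consumed, because it could otherwise cleave the diketone by retro-Claisen attack; in 14 the diketone is locked as a vinylogous ester and that path is closed. In the second stage copper methoxide replaces the remaining bromide at C5 (copper-mediated methoxylation of an aryl bromide, helped here by coordination of copper to the peri C4=O), forming C5–OMe. Argon is needed because copper enolates of 1,3-diketones are cleaved by oxygen. The later distinction of C5 from C6 and C8 is secured by position alone, since only the new methoxyl is peri to the carbonyl.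

Step 9
Reactants: 15 3,7-bis(benzyloxy)-2-[3,4-bis(benzyloxy)phenyl]-5,6,8-trimethoxy-4H-chromen-4-one
Product: 16 2-(3,4-dihydroxyphenyl)-3,5,7-trihydroxy-6,8-dimethoxy-4H-chromen-4-one (3,5,7,3',4'-pentahydroxy-6,8-dimethoxyflavone)
Conditions: BCl3 (1 M in CH2Cl2, ca. 15 equiv), C6HMe5 (10 equiv), CH2Cl2, −78 → 0 °C; then MeOH
Reagents that add atoms: none
Why: Lewis-acid cleavage of aryl benzyl ethers with pentamethylbenzene as benzyl cation trap, combined with chelation-controlled demethylation: boron bound between C4=O and the C5 oxygen activates only the peri methyl ether towards chloride, while C6–OMe and C8–OMe have no such chelate and ordinary aryl methyl ethers should be inert to BCl3 at or below 0 °C. The trap prevents C-benzylation of ring B, and the acidic, non-oxidising medium suits the catechol and the 3-hydroxy-4-pyranone that are uncovered.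

## Compound list

1 | syringaldehyde (4-hydroxy-3,5-dimethoxybenzaldehyde) | COc1cc(C=O)cc(OC)c1O | starting material
2 | 4-(benzyloxy)-3,5-dimethoxybenzaldehyde | COc1cc(C=O)cc(OC)c1OCc1ccccc1 | intermediate
3 | 4-(benzyloxy)-2,6-dibromo-3,5-dimethoxybenzaldehyde | COc1c(OCc2ccccc2)c(OC)c(Br)c(C=O)c1Br | intermediate
4 | 4-bromocatechol (4-bromobenzene-1,2-diol) | Oc1ccc(Br)cc1O | starting material
5 | 1,2-bis(benzyloxy)-4-bromobenzene | Brc1ccc(OCc2ccccc2)c(OCc2ccccc2)c1 | intermediate
6 | benzyloxyacetic acid | OC(=O)COCc1ccccc1 | starting material
7 | 2-(benzyloxy)-1-(1H-imidazol-1-yl)ethan-1-one | O=C(COCc1ccccc1)n1ccnc1 | intermediate (not isolated)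
8 | 2-(benzyloxy)-N-methoxy-N-methylacetamide | CON(C)C(=O)COCc1ccccc1 | intermediate
9 | [3,4-bis(benzyloxy)phenyl]lithium | [Li]c1ccc(OCc2ccccc2)c(OCc2ccccc2)c1 | intermediate (not isolated)
10 | 2-(benzyloxy)-1-[3,4-bis(benzyloxy)phenyl]ethan-1-one | O=C(COCc1ccccc1)c1ccc(OCc2ccccc2)c(OCc2ccccc2)c1 | intermediate
11 | lithium (Z)-2-(benzyloxy)-1-[3,4-bis(benzyloxy)phenyl]ethen-1-olate (chelated geometry expected, without consequence) | [Li+].[O-]/C(=C\OCc1ccccc1)c1ccc(OCc2ccccc2)c(OCc2ccccc2)c1 | intermediate (not isolated)
12 | 2-(benzyloxy)-3-[4-(benzyloxy)-2,6-dibromo-3,5-dimethoxyphenyl]-1-[3,4-bis(benzyloxy)phenyl]-3-hydroxypropan-1-one (mixture of diastereomers, each racemic) | COc1c(OCc2ccccc2)c(OC)c(Br)c(C(O)C(OCc2ccccc2)C(=O)c2ccc(OCc3ccccc3)c(OCc3ccccc3)c2)c1Br | intermediate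
13 | 2-(benzyloxy)-1-[4-(benzyloxy)-2,6-dibromo-3,5-dimethoxyphenyl]-3-[3,4-bis(benzyloxy)phenyl]propane-1,3-dione (enolisable, no fixed stereocentre) | COc1c(OCc2ccccc2)c(OC)c(Br)c(C(=O)C(OCc2ccccc2)C(=O)c2ccc(OCc3ccccc3)c(OCc3ccccc3)c2)c1Br | intermediate
14 | 3,7-bis(benzyloxy)-2-[3,4-bis(benzyloxy)phenyl]-5-bromo-6,8-dimethoxy-4H-chromen-4-one | COc1c(OCc2ccccc2)c(OC)c2oc(-c3ccc(OCc4ccccc4)c(OCc4ccccc4)c3)c(OCc3ccccc3)c(=O)c2c1Br | intermediate (not isolated)
15 | 3,7-bis(benzyloxy)-2-[3,4-bis(benzyloxy)phenyl]-5,6,8-trimethoxy-4H-chromen-4-one | COc1c(OCc2ccccc2)c(OC)c2oc(-c3ccc(OCc4ccccc4)c(OCc4ccccc4)c3)c(OCc3ccccc3)c(=O)c2c1OC | intermediate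
16 | 2-(3,4-dihydroxyphenyl)-3,5,7-trihydroxy-6,8-dimethoxy-4H-chromen-4-one | COc1c(O)c(OC)c2oc(-c3ccc(O)c(O)c3)c(O)c(=O)c2c1O | target

## Step count and least certain steps

Total: 9 steps. Longest linear sequence: 6 steps (steps 1, 2, 6, 7, 8, 9; the branches through steps 3 and 5 and through steps 4 and 5 are equally long).

Step 8 (key step). What may go wrong:
- slow copper insertion at a ring whose acyl group is twisted out of plane by two ortho bromines, so that unconsumed diketone is cleaved by retro-Claisen attack once methoxide is added;
- hydrodebromination at C5 in competition with methoxylation;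
- reversible opening of the pyranone by methoxide at C2.

The fallback sets out from 13, separates the two events and forms the C5–O bond by a different mechanism. 13 would be cyclised with CuBr and K2CO3 alone and 14 isolated. Miyaura borylation (B2pin2, Pd(OAc)2, SPhos, KOAc, dioxane, 90 °C) would give 3,7-bis(benzyloxy)-2-[3,4-bis(benzyloxy)phenyl]-6,8-dimethoxy-5-(4,4,5,5-tetramethyl-1,3,2-dioxaborolan-2-yl)-4H-chromen-4-one F1. Oxidation with NaBO3·4H2O in THF/water would give 3,7-bis(benzyloxy)-2-[3,4-bis(benzyloxy)phenyl]-5-hydroxy-6,8-dimethoxy-4H-chromen-4-one F2. Hydrogenolysis of F2 (H2, Pd/C, palladium on carbon, EtOAc/MeOH) would return to the route at 16, with no demethylation needed.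

Step 9. What may go wrong:
- loss of the C6 or C8 methyl group on long exposure to the large excess of BCl3, possibly assisted by the boron aryloxide formed at C7;
- incomplete removal of one of the benzyl groups;
- benzylation of ring B if the cation trap is outrun.

The fallback sets out from 15 and separates the two cleavages by mechanism. A small excess of BCl3 at −78 → −20 °C for a short time would cleave the chelated methyl ether to 3,7-bis(benzyloxy)-2-[3,4-bis(benzyloxy)phenyl]-5-hydroxy-6,8-dimethoxy-4H-chromen-4-one F3 (identical with F2). Any premature loss of a benzyl group at this stage would be harmless. Hydrogenolysis (H2, Pd/C, EtOAc/MeOH), which cannot touch a methyl ether, would then give 16.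

Step 6. What may go wrong: reversion of the crowded lithium aldolate to its components before or during the quench, or sluggish addition to the doubly ortho-substituted aldehyde. The fallback sets out from 3 and joins the fragments at the acid oxidation level, which also bypasses step 7. Pinnick oxidation (NaClO2, NaH2PO4, 2-methyl-2-butene, t-BuOH/water) would give 4-(benzyloxy)-2,6-dibromo-3,5-dimethoxybenzoic acid F4. (COCl)2 with catalytic DMF would give 4-(benzyloxy)-2,6-dibromo-3,5-dimethoxybenzoyl chloride F5. F5 would acylate 10 at carbon under soft enolisation (MgBr2·OEt2, i-Pr2NEt, CH2Cl2; a Claisen-type condensation through the magnesium chelate of the α-alkoxy ketone), returning to the route at 13.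

Step 2. What may go wrong: arrest after the first bromination, or loss of the benzyl group if HBr is not fully buffered. The fallback sets out from 1 and introduces the bromines before the benzyl group. Acetylation (Ac2O, pyridine) would give 4-formyl-2,6-dimethoxyphenyl acetate F6. Bromination (Br2, NaOAc, AcOH) would give 3,5-dibromo-4-formyl-2,6-dimethoxyphenyl acetate F7, whose ester is indifferent to HBr. Methanolysis (K2CO3, MeOH) would release 2,6-dibromo-4-hydroxy-3,5-dimethoxybenzaldehyde F8, which, after removal of the methanol, would be benzylated as in step 1 (BnBr, K2CO3, DMF), returning to the route at 3.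

## Further compounds

F1 | step 8 | 3,7-bis(benzyloxy)-2-[3,4-bis(benzyloxy)phenyl]-6,8-dimethoxy-5-(4,4,5,5-tetramethyl-1,3,2-dioxaborolan-2-yl)-4H-chromen-4-one | COc1c(OCc2ccccc2)c(OC)c2oc(-c3ccc(OCc4ccccc4)c(OCc4ccccc4)c3)c(OCc3ccccc3)c(=O)c2c1B1OC(C)(C)C(C)(C)O1
F2 | step 8 | 3,7-bis(benzyloxy)-2-[3,4-bis(benzyloxy)phenyl]-5-hydroxy-6,8-dimethoxy-4H-chromen-4-one | COc1c(OCc2ccccc2)c(OC)c2oc(-c3ccc(OCc4ccccc4)c(OCc4ccccc4)c3)c(OCc3ccccc3)c(=O)c2c1O
F3 | step 9 | 3,7-bis(benzyloxy)-2-[3,4-bis(benzyloxy)phenyl]-5-hydroxy-6,8-dimethoxy-4H-chromen-4-one | COc1c(OCc2ccccc2)c(OC)c2oc(-c3ccc(OCc4ccccc4)c(OCc4ccccc4)c3)c(OCc3ccccc3)c(=O)c2c1O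
F4 | step 6 | 4-(benzyloxy)-2,6-dibromo-3,5-dimethoxybenzoic acid | COc1c(OCc2ccccc2)c(OC)c(Br)c(C(=O)O)c1Br
F5 | step 6 | 4-(benzyloxy)-2,6-dibromo-3,5-dimethoxybenzoyl chloride | COc1c(OCc2ccccc2)c(OC)c(Br)c(C(Cl)=O)c1Br
F6 | step 2 | 4-formyl-2,6-dimethoxyphenyl acetate | COc1cc(C=O)cc(OC)c1OC(C)=O
F7 | step 2 | 3,5-dibromo-4-formyl-2,6-dimethoxyphenyl acetate | COc1c(OC(C)=O)c(OC)c(Br)c(C=O)c1Br
F8 | step 2 | 2,6-dibromo-4-hydroxy-3,5-dimethoxybenzaldehyde | COc1c(O)c(OC)c(Br)c(C=O)c1Br
A1 | alternative 1 | methyl 8-(benzyloxy)-2,4-dimethoxy-3,5,7-trioxooctanoate | COC(=O)C(OC)C(=O)C(OC)C(=O)CC(=O)COCc1ccccc1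
A2 | alternative 1 | 2-(benzyloxy)-1-(2,4,6-trihydroxy-3,5-dimethoxyphenyl)ethan-1-one | COc1c(O)c(OC)c(O)c(C(=O)COCc2ccccc2)c1O
A3 | alternative 2 | quercetin | O=c1c(O)c(-c2ccc(O)c(O)c2)oc2cc(O)cc(O)c12
A4 | alternative 2 | 3,7-bis(benzyloxy)-2-[3,4-bis(benzyloxy)phenyl]-5-hydroxy-4H-chromen-4-one | Oc1cc(OCc2ccccc2)cc2oc(-c3ccc(OCc4ccccc4)c(OCc4ccccc4)c3)c(OCc3ccccc3)c(=O)c12
A5 | alternative 2 | 3,7-bis(benzyloxy)-2-[3,4-bis(benzyloxy)phenyl]-6,8-dibromo-5-hydroxy-4H-chromen-4-one | Oc1c(Br)c(OCc2ccccc2)c(Br)c2oc(-c3ccc(OCc4ccccc4)c(OCc4ccccc4)c3)c(OCc3ccccc3)c(=O)c12
A6 | alternative 2 | 3,7-bis(benzyloxy)-2-[3,4-bis(benzyloxy)phenyl]-5-hydroxy-6,8-dimethoxy-4H-chromen-4-one | COc1c(OCc2ccccc2)c(OC)c2oc(-c3ccc(OCc4ccccc4)c(OCc4ccccc4)c3)c(OCc3ccccc3)c(=O)c2c1O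
A7 | alternative 3 | 5-(benzyloxy)-4,6-dimethoxy-2-(trimethylsilyl)-1,3-phenylene bis(trifluoromethanesulfonate) | COc1c(OCc2ccccc2)c(OC)c(OS(=O)(=O)C(F)(F)F)c([Si](C)(C)C)c1OS(=O)(=O)C(F)(F)F
A8 | alternative 3 | 3-[3,4-bis(benzyloxy)phenyl]prop-2-ynoic acid | OC(=O)C#Cc1ccc(OCc2ccccc2)c(OCc2ccccc2)c1
A9 | alternative 3 | 7-(benzyloxy)-2-[3,4-bis(benzyloxy)phenyl]-6,8-dimethoxy-4-oxo-4H-chromen-5-yl trifluoromethanesulfonate | COc1c(OCc2ccccc2)c(OC)c2oc(-c3ccc(OCc4ccccc4)c(OCc4ccccc4)c3)cc(=O)c2c1OS(=O)(=O)C(F)(F)F
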